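The flavonol is disconnected in ring C at C4–C4a. This leads back to a (2E)-2-alkoxy-3-aryl-3-aryloxyacrylic acid that already holds O1–C2, C2–C3, O3 and ring B. Activating its carboxyl group makes C4 an acyl electrophile, which ring A captures. One operation therefore forms the last skeletal bond, closes ring C and delivers the differentially protected quercetin core. The step exploits the local symmetry of ring A: in the 3,5-bis(allyloxy)phenyl ether of O1, the two carbons ortho to O1 (future C4a and C8) are equivalent, each para to an allyloxy oxygen. The precursor carries methoxymethyl on O3, allyl on O5, O7, O4' and benzyl on O3'.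

Key step: step 10

Assumption: the aryl sulfate monoesters 19 and 20 are handled and stored as triethylammonium salts; names and SMILES give the protonated neutral form, which the cation exchange at the end of step 13 sets free just before use.

Remark on the precursor: O3 is carried as a methoxymethyl acetal, not an allyl ether, because a 2-allyloxyacrylate is an allyl vinyl ether with an acceptor on the oxygen-bearing carbon and two donors on the terminus (primed for a Gosteli–Claisen [3,3] shift to an α-keto ester), and its glycolate enolate is open to a [2,3]-Wittig shift; the aryl allyl ethers on O5, O7 and O4' have no such low-temperature pathway.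

Remark on geometry: both alkene carbons bear oxygen, so the isomer with the aryloxy group cis to the carboxyl group is the E isomer; this geometry is drawn for 9, 10, 13, 14 and 15.

Step 1
Reactants: 1 3,4-dihydroxybenzaldehyde
Product: 2 4-(allyloxy)-3-hydroxybenzaldehyde
Conditions: allyl bromide (1.1 equiv), NaHCO3, NaI (cat.), DMF, 40 °C
Reagents that add atoms: allyl bromide, C=CCBr
Why: Williamson ether synthesis in which the weak base ionises only the more acidic 4-OH (para to the formyl group), so that the future O4' is allylated and the future O3' stays free.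

Step 2
Reactants: 2 4-(allyloxy)-3-hydroxybenzaldehyde
Product: 3 4-(allyloxy)-3-(benzyloxy)benzaldehyde
Conditions: BnBr, K2CO3, DMF, rt
Reagents that add atoms: benzyl bromide, BrCc1ccccc1
Why: Williamson benzylation of the only remaining phenol puts the non-migrating, late-cleaved benzyl group on the oxygen that must end unsulfated (O3').

Step 3
Reactants: 4 methyl glycolate
Product: 5 methyl 2-(methoxymethoxy)acetate
Conditions: MOMCl, i-Pr2NEt, CH2Cl2, 0 °C to rt
Reagents that add atoms: chloromethyl methyl ether, COCCl
Why: Acetal-type O-alkylation of the primary alcohol by the oxocarbenium-like electrophile gives a glycolate whose O3 substituent has no allylic π bond and so cannot enter sigmatropic shifts at any later enolate or enol ether stage.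

Step 4
Reactants: 5 methyl 2-(methoxymethoxy)acetate; 3 4-(allyloxy)-3-(benzyloxy)benzaldehyde
Product: 7 methyl 3-[4-(allyloxy)-3-(benzyloxy)phenyl]-3-hydroxy-2-(methoxymethoxy)propanoate as racemic syn/anti mixture, via lithium enolate 6 (not isolated)
Conditions: LiN(i-Pr)2, THF, −78 °C; then 3, −78 °C; AcOH quench at −78 °C
Reagents that add atoms: none
Why: Lithium ester enolate aldol addition to a non-enolisable aldehyde is fast at −78 °C and avoids the self-condensation expected of a crossed ester condensation with an electron-rich benzoate, and the two new stereocentres are left uncontrolled because steps 5 and 6 erase both.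

Step 5
Reactants: 7 methyl 3-[4-(allyloxy)-3-(benzyloxy)phenyl]-3-hydroxy-2-(methoxymethoxy)propanoate
Product: 8 methyl 3-[4-(allyloxy)-3-(benzyloxy)phenyl]-2-(methoxymethoxy)-3-oxopropanoate (racemic, C2 configurationally labile)
Conditions: Dess–Martin periodinane, CH2Cl2, 0 °C to rt
Reagents that add atoms: none
Why: Dess–Martin oxidation of the benzylic secondary alcohol runs under nearly neutral conditions that leave the allyl, benzyl and acetal groups untouched and merges both diastereomers into one β-ketoester.

Step 6
Reactants: 8 methyl 3-[4-(allyloxy)-3-(benzyloxy)phenyl]-2-(methoxymethoxy)-3-oxopropanoate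
Product: 10 methyl (2E)-3-[4-(allyloxy)-3-(benzyloxy)phenyl]-2-(methoxymethoxy)-3-{[(trifluoromethyl)sulfonyl]oxy}prop-2-enoate, via sodium enolate 9 (not isolated)
Conditions: NaH, Et2O, 0 °C; then Tf2O, −78 to 0 °C
Reagents that add atoms: trifluoromethanesulfonic anhydride, O=S(=O)(C(F)(F)F)OS(=O)(=O)C(F)(F)F
Why: O-sulfonylation of a β-ketoester enolate (enol triflate formation), in which sodium chelation between the enolate oxygen and the ester carbonyl holds these groups cis and should therefore give the E triflate.

Step 7
Reactants: 11 phloroglucinol (anhydrous)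
Product: 12 3,5-bis(allyloxy)phenol
Conditions: allyl bromide (2.0 equiv), K2CO3 (2.2 equiv), DMF, rt
Reagents that add atoms: allyl bromide, C=CCBr
Why: Williamson ether synthesis run to the statistical diether on a cheap side-branch material, with the polar aprotic medium favouring O- over C-allylation and the mono- and triethers removed by chromatography.

Step 8
Reactants: 10 methyl (2E)-3-[4-(allyloxy)-3-(benzyloxy)phenyl]-2-(methoxymethoxy)-3-{[(trifluoromethyl)sulfonyl]oxy}prop-2-enoate; 12 3,5-bis(allyloxy)phenol
Product: 13 methyl (2E)-3-[4-(allyloxy)-3-(benzyloxy)phenyl]-3-[3,5-bis(allyloxy)phenoxy]-2-(methoxymethoxy)prop-2-enoate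
Conditions: Cs2CO3, DMF, 0 °C to rt
Reagents that add atoms: none
Why: Nucleophilic vinylic substitution by addition–elimination, in which the caesium phenoxide adds through oxygen to the β-carbon of the triflyloxyacrylate and the resulting ester enolate expels triflate, normally with retention, so that O1–C2 forms with the aryloxy group cis to the ester.

Step 9
Reactants: 13 methyl (2E)-3-[4-(allyloxy)-3-(benzyloxy)phenyl]-3-[3,5-bis(allyloxy)phenoxy]-2-(methoxymethoxy)prop-2-enoate
Product: 14 (2E)-3-[4-(allyloxy)-3-(benzyloxy)phenyl]-3-[3,5-bis(allyloxy)phenoxy]-2-(methoxymethoxy)prop-2-enoic acid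
Conditions: LiOH·H2O, THF–MeOH–H2O, rt to 40 °C; then 1 M HCl to pH 3, 0 °C
Reagents that add atoms: lithium hydroxide, [Li+].[OH-]
Why: Saponification (acyl–oxygen ester hydrolysis) touches only the methyl ester, since the ethers, the acetal and the push–pull enol ether are inert to aqueous hydroxide and the brief cold acidification spares the acetal.

Step 10
Reactants: 14 (2E)-3-[4-(allyloxy)-3-(benzyloxy)phenyl]-3-[3,5-bis(allyloxy)phenoxy]-2-(methoxymethoxy)prop-2-enoic acid
Product: 16 5,7-bis(allyloxy)-2-[4-(allyloxy)-3-(benzyloxy)phenyl]-3-(methoxymethoxy)-4H-chromen-4-one, via mixed trifluoroacetic anhydride 15 (not isolated)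
Conditions: (CF3CO)2O (2.5 equiv), CH2Cl2 (0.05 M), 0 °C to rt; aq NaHCO3 quench
Reagents that add atoms: none
Why: Trifluoroacetic anhydride turns acid 14 into mixed anhydride 15, whose acyl carbon C4 (as such or after ionisation to the acylium ion) is attacked by a ring A carbon ortho to O1, and proton loss from the arenium ion gives chromenone 16 (intramolecular Friedel–Crafts acylation). The closest known reaction types are the cyclisation of β-aryloxycinnamic acids to flavones (Ruhemann flavone synthesis) and the anhydride-mediated closure of aryloxy acids to chromanones and xanthones. Ring C closes in a 6-exo-trig mode at the anhydride carbonyl, which only the E isomer can reach, and any Z isomer should equilibrate through reversible protonation at the future C3 of the push–pull alkene by the released acid, with closure draining the equilibrium. No stereocentre is formed. Regioselectivity comes from the symmetry of ring A (the two carbons ortho to O1 are equivalent and the third free carbon, para to O1, is out of reach), while chemoselectivity over ring B (five-membered indenone closure) and over intermolecular trifluoroacetylation rests on the three mutually reinforcing oxygen donors of ring A and on intramolecularity. No Lewis acid is present, so the allyl and benzyl ethers should persist, and a methoxymethyl group lost after closure would only anticipate step 11.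

Step 11
Reactants: 16 5,7-bis(allyloxy)-2-[4-(allyloxy)-3-(benzyloxy)phenyl]-3-(methoxymethoxy)-4H-chromen-4-one
Product: 18 2-[3-(benzyloxy)-4-hydroxyphenyl]-3,5,7-trihydroxy-4H-chromen-4-one (3'-O-benzylquercetin), via 3-O-methoxymethyl-3'-O-benzylquercetin 17 (not isolated)
Conditions: Pd(PPh3)4 (5 mol %), morpholine (10 equiv), THF–MeOH, rt, argon; then excess HCl in MeOH, 45 °C
Reagents that add atoms: none
Why: Tsuji–Trost type deallylation, in which zerovalent palladium ionises each aryl allyl ether to a π-allyl complex that morpholine intercepts, leaves the benzyl ether and acetal untouched, and the following acid-catalysed acetal exchange with methanol frees O3.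

Step 12
Reactants: 18 3'-O-benzylquercetin
Product: 19 3'-O-benzylquercetin 3,7,4'-tris(hydrogen sulfate)
Conditions: SO3·NEt3 (8 equiv), N,N-dimethylacetamide, 50 °C
Reagents that add atoms: sulfur trioxide–triethylamine complex, CC[N+](CC)(CC)S(=O)(=O)[O-]
Why: Sulfation of phenols with an amine–SO3 complex reaches the acidic 7-OH and 4'-OH and the enolic 3-OH, whereas O3' is blocked as its benzyl ether and the 5-OH, held in a six-membered hydrogen bond to the C4 carbonyl, needs far more forcing conditions.

Step 13
Reactants: 19 3'-O-benzylquercetin 3,7,4'-tris(hydrogen sulfate)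
Product: 20 quercetin 3,4',7-trisulfate
Conditions: H2 (1 atm), 10% Pd/C, MeOH–H2O, rt; then Dowex 50WX8 (H+ form), H2O, 4 °C, freeze-drying
Reagents that add atoms: none
Why: Catalytic hydrogenolysis cleaves the benzyl aryl ether under neutral conditions to which aryl sulfate salts and the flavonol C2=C3 bond are inert, and the cold cation exchange gives the protonated form.

Compound list
1 | 3,4-dihydroxybenzaldehyde | O=Cc1ccc(O)c(O)c1 | starting material
2 | 4-(allyloxy)-3-hydroxybenzaldehyde | O=Cc1ccc(OCC=C)c(O)c1 | intermediate
3 | 4-(allyloxy)-3-(benzyloxy)benzaldehyde | O=Cc1ccc(OCC=C)c(OCc2ccccc2)c1 | intermediate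
4 | methyl glycolate | COC(=O)CO | starting material
5 | methyl 2-(methoxymethoxy)acetate | COCOCC(=O)OC | intermediate
6 | lithium enolate of 5 (geometry of no consequence) | [Li+].[O-]C(OC)=COCOC | intermediate
7 | methyl 3-[4-(allyloxy)-3-(benzyloxy)phenyl]-3-hydroxy-2-(methoxymethoxy)propanoate (racemic syn/anti mixture) | COC(=O)C(OCOC)C(O)c1ccc(OCC=C)c(OCc2ccccc2)c1 | intermediate
8 | methyl 3-[4-(allyloxy)-3-(benzyloxy)phenyl]-2-(methoxymethoxy)-3-oxopropanoate (racemic) | COC(=O)C(OCOC)C(=O)c1ccc(OCC=C)c(OCc2ccccc2)c1 | intermediate
9 | chelated sodium (E)-enolate of 8 (enolate oxygen cis to the ester) | [Na+].COC(=O)/C(OCOC)=C(\[O-])c1ccc(OCC=C)c(OCc2ccccc2)c1 | intermediate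
10 | methyl (2E)-3-[4-(allyloxy)-3-(benzyloxy)phenyl]-2-(methoxymethoxy)-3-{[(trifluoromethyl)sulfonyl]oxy}prop-2-enoate | COC(=O)/C(OCOC)=C(\OS(=O)(=O)C(F)(F)F)c1ccc(OCC=C)c(OCc2ccccc2)c1 | intermediate
11 | phloroglucinol | Oc1cc(O)cc(O)c1 | starting material
12 | 3,5-bis(allyloxy)phenol | Oc1cc(OCC=C)cc(OCC=C)c1 | intermediate
13 | methyl (2E)-3-[4-(allyloxy)-3-(benzyloxy)phenyl]-3-[3,5-bis(allyloxy)phenoxy]-2-(methoxymethoxy)prop-2-enoate | COC(=O)/C(OCOC)=C(\Oc1cc(OCC=C)cc(OCC=C)c1)c1ccc(OCC=C)c(OCc2ccccc2)c1 | intermediate
14 | (2E)-3-[4-(allyloxy)-3-(benzyloxy)phenyl]-3-[3,5-bis(allyloxy)phenoxy]-2-(methoxymethoxy)prop-2-enoic acid | OC(=O)/C(OCOC)=C(\Oc1cc(OCC=C)cc(OCC=C)c1)c1ccc(OCC=C)c(OCc2ccccc2)c1 | intermediate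
15 | mixed anhydride of 14 with trifluoroacetic acid (E) | O=C(OC(=O)C(F)(F)F)/C(OCOC)=C(\Oc1cc(OCC=C)cc(OCC=C)c1)c1ccc(OCC=C)c(OCc2ccccc2)c1 | intermediate
16 | 5,7-bis(allyloxy)-2-[4-(allyloxy)-3-(benzyloxy)phenyl]-3-(methoxymethoxy)-4H-chromen-4-one | O=c1c(OCOC)c(-c2ccc(OCC=C)c(OCc3ccccc3)c2)oc2cc(OCC=C)cc(OCC=C)c12 | intermediate
17 | 2-[3-(benzyloxy)-4-hydroxyphenyl]-5,7-dihydroxy-3-(methoxymethoxy)-4H-chromen-4-one | O=c1c(OCOC)c(-c2ccc(O)c(OCc3ccccc3)c2)oc2cc(O)cc(O)c12 | intermediate
18 | 2-[3-(benzyloxy)-4-hydroxyphenyl]-3,5,7-trihydroxy-4H-chromen-4-one (3'-O-benzylquercetin) | O=c1c(O)c(-c2ccc(O)c(OCc3ccccc3)c2)oc2cc(O)cc(O)c12 | intermediate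
19 | 3'-O-benzylquercetin 3,7,4'-tris(hydrogen sulfate) | O=c1c(OS(=O)(=O)O)c(-c2ccc(OS(=O)(=O)O)c(OCc3ccccc3)c2)oc2cc(OS(=O)(=O)O)cc(O)c12 | intermediate
20 | quercetin 3,4',7-trisulfate | O=c1c(OS(=O)(=O)O)c(-c2ccc(OS(=O)(=O)O)c(O)c2)oc2cc(OS(=O)(=O)O)cc(O)c12 | target

Total step count: 13. Longest linear sequence: 11 steps (1, 2, 4, 5, 6, 8, 9, 10, 11, 12, 13).

Steps most likely to fail

1. Step 10 (key step).
- What may go wrong: intermolecular trifluoroacetylation of ring A may outrun ring closure. The methoxymethyl group may be lost to acid before closure, or its acetal oxygen may participate at the activated carboxyl. The wrong alkene geometry may close onto ring B.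
- Fallback: the same bond is made with reversed polarity, setting out from 13 and skipping steps 9 and 10.
- N-Iodosuccinimide in MeCN at 0 °C should iodinate ring A ortho to O1 and para to an allyloxy group. This gives methyl (2E)-3-[4-(allyloxy)-3-(benzyloxy)phenyl]-3-[3,5-bis(allyloxy)-2-iodophenoxy]-2-(methoxymethoxy)prop-2-enoate F1. The isomer iodinated between the two allyloxy groups is removed by chromatography.
- Iodine–magnesium exchange with i-PrMgCl·LiCl in THF at −20 °C then gives an arylmagnesium. It attacks the cis methyl ester and expels methoxide (Parham-type cyclisation), which comes back to the route at 16 under non-acidic conditions.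

2. Step 8.
- What may go wrong: the phenoxide may attack sulfur instead of carbon (triflyl transfer, which returns the ketoester enolate). The ambident phenoxide may react through carbon instead of oxygen. Addition to the hindered, donor-substituted β-carbon may be slow.
- Fallback: O1–C2 is built at an sp3 carbon by epoxide opening, setting out from 3 and 12.
- Darzens condensation of 3 with methyl chloroacetate (NaOMe, THF–MeOH, −10 °C to rt) gives methyl trans-3-[4-(allyloxy)-3-(benzyloxy)phenyl]oxirane-2-carboxylate F2.
- Phenol 12 with K2CO3 in DMF at 60 °C opens the epoxide at the benzylic carbon, giving methyl 3-[4-(allyloxy)-3-(benzyloxy)phenyl]-3-[3,5-bis(allyloxy)phenoxy]-2-hydroxypropanoate F3.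
- Dess–Martin oxidation gives methyl 3-[4-(allyloxy)-3-(benzyloxy)phenyl]-3-[3,5-bis(allyloxy)phenoxy]-2-oxopropanoate F4.
- The sodium enolate of F4 (NaH, THF, 0 °C) is alkylated on oxygen by the hard electrophile MOMCl, which comes back to the route at 13. An E/Z mixture is acceptable because the isomers equilibrate under the acid of step 10.

3. Step 12.
- What may go wrong: sulfation at the hindered O3 or O4' may be incomplete. Sulfation may creep onto O5 when the reaction is forced. Material may be lost in isolating a very polar polyanion.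
- Fallback: the sulfates are carried as neutral diesters, setting out from 18.
- 2,2,2-Trichloroethyl chlorosulfate (3.3 equiv), Et3N and DMAP in THF at 0 °C to rt should give 3'-O-benzylquercetin 3,7,4'-tris(2,2,2-trichloroethyl sulfate) F5, which can be purified on silica.
- Zn dust with HCO2NH4 in MeOH at rt removes the three trichloroethyl groups by reductive fragmentation. This comes back to the route at 19 (as its ammonium salt), ready for step 13.

Further compounds
F1 | step 10 | methyl (2E)-3-[4-(allyloxy)-3-(benzyloxy)phenyl]-3-[3,5-bis(allyloxy)-2-iodophenoxy]-2-(methoxymethoxy)prop-2-enoate | COC(=O)/C(OCOC)=C(\Oc1cc(OCC=C)cc(OCC=C)c1I)c1ccc(OCC=C)c(OCc2ccccc2)c1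
F2 | step 8 | methyl trans-3-[4-(allyloxy)-3-(benzyloxy)phenyl]oxirane-2-carboxylate (racemic, one enantiomer drawn) | COC(=O)[C@H]1[C@@H](O1)c2ccc(OCC=C)c(OCc3ccccc3)c2
F3 | step 8 | methyl 3-[4-(allyloxy)-3-(benzyloxy)phenyl]-3-[3,5-bis(allyloxy)phenoxy]-2-hydroxypropanoate (racemic, relative configuration of no consequence) | COC(=O)C(O)C(Oc1cc(OCC=C)cc(OCC=C)c1)c1ccc(OCC=C)c(OCc2ccccc2)c1
F4 | step 8 | methyl 3-[4-(allyloxy)-3-(benzyloxy)phenyl]-3-[3,5-bis(allyloxy)phenoxy]-2-oxopropanoate (racemic) | COC(=O)C(=O)C(Oc1cc(OCC=C)cc(OCC=C)c1)c1ccc(OCC=C)c(OCc2ccccc2)c1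
F5 | step 12 | 3'-O-benzylquercetin 3,7,4'-tris(2,2,2-trichloroethyl sulfate) | O=c1c(OS(=O)(=O)OCC(Cl)(Cl)Cl)c(-c2ccc(OS(=O)(=O)OCC(Cl)(Cl)Cl)c(OCc3ccccc3)c2)oc2cc(OS(=O)(=O)OCC(Cl)(Cl)Cl)cc(O)c12
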